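**Plan**
- Retrosynthetic cuts, in order: C3–Br (electrophilic bromination), N1–S of a temporary tosyl group, N1–C2 of the pyrrole ring, then C2=C3 (aldehyde olefination).
- Enabling feature: C2 of the pyrrole ring carries N1 and a bromine at once. It is therefore the CBr2 end of an ortho-amino ArCH=CBr2 unit in which one bromide has been traded for nitrogen. C3 is the former aldehyde carbon.
- Forward: the benzene ring is bought complete, with C6–Br in place, as 4-bromo-2-nitrobenzaldehyde. CBr4 supplies C2 and its bromine, and NO2 becomes NH2 and then NHTs.
- The pyrrole ring is the only ring made. It closes by N1–C2 bond formation under base without any metal, then the tosyl group is hydrolysed off and NBS fills C3.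
- Stereochemistry: the target is flat and achiral, with no stereocentre and no configured double bond, so nothing needs control.

Key step: step 4

Assumption: nitrogen passes through the ring closure as its p-toluenesulfonamide. A carbonate base can generate the sulfonamide anion but not an NH2 anion, and that anion is the nucleophile for which metal-free closure onto a CH=CBr2 unit is established. The free aniline and the free indole stand directly before and after this detour.

**Step 1**
Reactants: 1 4-bromo-2-nitrobenzaldehyde; 2 carbon tetrabromide; 3 triphenylphosphine
Product: 5 4-bromo-1-(2,2-dibromovinyl)-2-nitrobenzene, via dibromomethylenetriphenylphosphorane 4 (not isolated)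
Conditions: CBr4 (1.5 equiv), PPh3 (3 equiv), CH2Cl2, 0 °C to rt
Reagents that add atoms: carbon tetrabromide (2), BrC(Br)(Br)Br
Why: Ramirez olefination (first stage of the Corey–Fuchs sequence), in which PPh3 and CBr4 generate ylide 4, which undergoes a Wittig reaction with the electron-poor, non-enolisable aldehyde of 1 while the nitro group and the aryl bromide are inert to the phosphorus reagents at this temperature.

**Step 2**
Reactants: 5 4-bromo-1-(2,2-dibromovinyl)-2-nitrobenzene
Product: 6 5-bromo-2-(2,2-dibromovinyl)aniline
Conditions: Fe powder (5 equiv), AcOH, EtOH, 80 °C
Reagents that add atoms: none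
Why: Béchamp-type iron/acid reduction delivers electrons and protons stepwise to the nitro group, which is far easier to reduce than the vinylic or aryl C–Br bonds, so the hydrogenolysis expected under catalytic hydrogenation is avoided, and the method is standard for 2-(2,2-dibromovinyl)nitroarenes.

**Step 3**
Reactants: 6 5-bromo-2-(2,2-dibromovinyl)aniline
Product: 7 N-[5-bromo-2-(2,2-dibromovinyl)phenyl]-4-methylbenzenesulfonamide
Conditions: TsCl (1.1 equiv), pyridine, CH2Cl2, 0 °C to rt
Reagents that add atoms: p-toluenesulfonyl chloride, Cc1ccc(cc1)S(=O)(=O)Cl
Why: Hinsberg-type sulfonylation of a primary aniline in pyridine should stop at the monosulfonamide because the ortho substituent and the weak base disfavour a second sulfonylation, and it makes the N–H acidic enough for a carbonate base to generate the nitrogen nucleophile in step 4.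

**Step 4**
Reactants: 7 N-[5-bromo-2-(2,2-dibromovinyl)phenyl]-4-methylbenzenesulfonamide
Product: 9 2,6-dibromo-1-tosyl-1H-indole, via bromoalkyne sulfonamide 8 (not isolated)
Conditions: Cs2CO3 (2.5 equiv), DMF, 80 °C, N2
Reagents that add atoms: none
Why: Cs2CO3 first ionises the sulfonamide N–H and then removes the vinylic hydrogen with anti loss of the bromide trans to it, giving bromoalkyne 8, whose bromine-bearing sp carbon lies within reach of the ortho nitrogen anion. Attack of N1 on that carbon forms N1–C2 and closes the pyrrole ring in a 5-endo-dig mode (allowed for alkynes, whereas direct addition–elimination on the alkene would be a less favourable 5-endo-trig event), and the C3 vinyl anion is protonated by hydrogen carbonate, so C2 keeps its second bromine. The closest known reaction type is the transition-metal-free, carbonate- or fluoride-promoted cyclisation of N-sulfonyl-2-(2,2-dibromovinyl)anilines to 2-bromoindoles, a relative of the base-mediated 5-endo-dig hydroamination of 2-alkynylsulfonanilides. No stereocentre is created. The vinylic C–Br must react in preference to the aryl C6–Br and the new C2–Br, and this is secured because no metal able to insert into C–Br bonds is present and neither of those bromides can be eliminated or is activated for SNAr, so only the CH=CBr2 unit responds to base. Addition at the bromine-bearing carbon rather than the aryl-bearing one is enforced by the ortho tether, since the alternative would be a strained 4-exo closure.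

**Step 5**
Reactants: 9 2,6-dibromo-1-tosyl-1H-indole
Product: 10 2,6-dibromo-1H-indole
Conditions: NaOH (2 M aq), 1,4-dioxane, 60 °C, N2, dark; crude 10 taken on without storage
Reagents that add atoms: none
Why: Alkaline hydrolysis of an N-sulfonylindole, in which hydroxide attacks sulfur and expels the dibromoindolyl anion (a good leaving group thanks to its two bromines), while the alcohol-free medium prevents formation of an alkylating sulfonate ester and the unactivated C2–Br and C6–Br bonds are not prone to SNAr.

**Step 6**
Reactants: 10 2,6-dibromo-1H-indole
Product: 11 2,3,6-tribromo-1H-indole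
Conditions: NBS (1.0 equiv), DMF, 0 °C, dark
Reagents that add atoms: N-bromosuccinimide, O=C1CCC(=O)N1Br
Why: Electrophilic aromatic substitution of an indole with NBS, in which C3 is the enamine-type carbon, the most nucleophilic site and the only unsubstituted pyrrole position, so one equivalent at low temperature should brominate there before the bromine-deactivated benzo ring reacts.

**Compound list**
1 | 4-bromo-2-nitrobenzaldehyde | O=Cc1ccc(Br)cc1[N+](=O)[O-] | starting material
2 | carbon tetrabromide | BrC(Br)(Br)Br | starting material
3 | triphenylphosphine | c1ccc(cc1)P(c1ccccc1)c1ccccc1 | starting material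
4 | dibromomethylenetriphenylphosphorane (not isolated) | BrC(Br)=P(c1ccccc1)(c1ccccc1)c1ccccc1 | intermediate
5 | 4-bromo-1-(2,2-dibromovinyl)-2-nitrobenzene | BrC(Br)=Cc1ccc(Br)cc1[N+](=O)[O-] | intermediate
6 | 5-bromo-2-(2,2-dibromovinyl)aniline | Nc1cc(Br)ccc1C=C(Br)Br | intermediate
7 | N-[5-bromo-2-(2,2-dibromovinyl)phenyl]-4-methylbenzenesulfonamide | Cc1ccc(cc1)S(=O)(=O)Nc1cc(Br)ccc1C=C(Br)Br | intermediate
8 | N-[5-bromo-2-(bromoethynyl)phenyl]-4-methylbenzenesulfonamide (not isolated) | Cc1ccc(cc1)S(=O)(=O)Nc1cc(Br)ccc1C#CBr | intermediate
9 | 2,6-dibromo-1-tosyl-1H-indole | Cc1ccc(cc1)S(=O)(=O)n1c(Br)cc2ccc(Br)cc12 | intermediate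
10 | 2,6-dibromo-1H-indole | Brc1ccc2cc(Br)[nH]c2c1 | intermediate
11 | 2,3,6-tribromo-1H-indole | Brc1ccc2c(Br)c(Br)[nH]c2c1 | target

Total step count: 6. Longest linear sequence: 6 steps (1 to 11).

**Steps most likely to fail**

Risk 1, step 4.
- Halophilic removal of bromine from the transient bromoalkyne before ring closure, or intermolecular N-addition and oligomerisation, would erode retention of the C2 bromine.
- The fallback sets out from 7 and installs the C2 bromine by metalation instead of by construction.
- Palladium-catalysed hydrogenolysis (Bu3SnH, Pd(PPh3)4, toluene, rt) comes first. Zerovalent palladium inserts into the less hindered C–Br bond of a 1,1-dibromoalkene much faster than into an aryl bromide. This should remove the bromine trans to the arene and give N-{5-bromo-2-[(Z)-2-bromovinyl]phenyl}-4-methylbenzenesulfonamide F1.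
- Ullmann–Goldberg-type intramolecular vinylic amidation (CuI, N,N'-dimethylethylenediamine, K2CO3, toluene, 90 °C) should then close the ring to 6-bromo-1-tosyl-1H-indole F2.
- Sulfonyl-directed deprotonation at C2 (LDA, THF, −78 °C, a base that does not exchange the aryl bromide) should give 6-bromo-2-lithio-1-tosyl-1H-indole F3.
- A quench with 1,2-dibromo-1,1,2,2-tetrachloroethane brings the sequence back to the route at 9.

Risk 2, step 5.
- Attack of hydroxide at C2 in competition with attack at sulfur (hydrolytic loss of the C2 bromine), or sluggish N–S cleavage, would undermine the deprotection.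
- The fallback does without the sulfonyl group altogether and sets out from 6.
- A Buchwald–Hartwig-type intramolecular vinylic amination of the free aniline (Pd(P(t-Bu)3)2 cat., K2CO3, toluene, 100 °C) should form N1–C2 directly.
- With this very bulky phosphine, oxidative addition of zerovalent palladium into C–Br bonds is reversible. Insertion into C6–Br or into the product C2–Br is therefore not a dead end, and only the productive five-ring reductive elimination drains the equilibrium.
- The fallback comes back to the route at 10 and makes no compound outside the list (F0).

Risk 3, step 6.
- Over-bromination in the benzo ring, or oxidation across C2–C3 by NBS with adventitious water, could compete, aggravated by decay of the unprotected 2-bromoindole while it waits.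
- The fallback reverses the order of bromination and deprotection and sets out from 9.
- Br2 in AcOH/CH2Cl2 at rt to 40 °C should brominate the tamed N-sulfonylindole at C3, still its most nucleophilic carbon, to give 2,3,6-tribromo-1-tosyl-1H-indole F4.
- Hydrolysis with aqueous NaOH in 1,4-dioxane at rt, made easier by the better tribromoindolyl leaving group, comes back to the route at 11, so the sensitive free dibromoindole is never handled.

**Further compounds**
F1 | step 4 | N-{5-bromo-2-[(Z)-2-bromovinyl]phenyl}-4-methylbenzenesulfonamide | Cc1ccc(cc1)S(=O)(=O)Nc1cc(Br)ccc1/C=C\Br
F2 | step 4 | 6-bromo-1-tosyl-1H-indole | Cc1ccc(cc1)S(=O)(=O)n1ccc2ccc(Br)cc12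
F3 | step 4 | 6-bromo-2-lithio-1-tosyl-1H-indole | [Li]c1cc2ccc(Br)cc2n1S(=O)(=O)c1ccc(C)cc1
F0 | step 5 | none | none
F4 | step 6 | 2,3,6-tribromo-1-tosyl-1H-indole | Cc1ccc(cc1)S(=O)(=O)n1c(Br)c(Br)c2ccc(Br)cc12
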